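**Two readings.** The constants of this flask are not given, so I replace them with two numbers read from the teal run and ask first how well each must be known.

| flask | starting material | coupling partner | free catalyst | second catalyst | remark | time |
|---|---|---|---|---|---|---|
| teal | 1.9 M | 0.45 equiv | 2.5 mol% | 0.5 mol% | run made earlier |  |
| flask | 1.9 M | 0.900 equiv | 2.5 mol% | 0.5 mol% |  | 8.0 d |
teal run (percent of the starting material charged)

| time / d | starting material / % | target / % | side product / % |
|---|---|---|---|
| 0.417 | 51.0 | 2.1 | 29.1 |
| 1.25 | 12.8 | 5.6 | 74.8 |
| 2.50 | 1.1 | 7.6 | 89.8 |
| 3.00 | 1.3 | 8.3 | 91.0 |
| 5.00 | 0 | 7.5 | 92.3 |
| 6.00 | 0 | 7.8 | 92.3 |
| 8.00 | 0.1 | 8.1 | 91.4 |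

(readings scatter by 0.3 percentage points)
- candidate steps: open intermediate -> side product; starting material + free catalyst -> free catalyst + open intermediate; second catalyst + open intermediate <-> catalyst intermediate; coupling partner + catalyst intermediate -> second catalyst + target; second catalyst -> spent catalyst
- the reaction counts as stopped when no species that holds the starting material changes by six tenths of a point or more over the second half of the time
- the state of affairs at 8.0 d: stopped, and by what, or still going (no working catalyst is left / forward and back rates have come level / the coupling partner has run out first / it is still moving / all of the starting material has reacted)
- share of the starting material used up at 8.0 d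
- target at 8.0 d, in percent of the starting material charged
- side product at 8.0 d, in percent of the starting material charged
- amount of target if the flask were left three thousand times as long, in percent of the starting material charged

**The clock.** For the conversion at 8.0 d, the rate of fall of starting material needs no great accuracy. Its fraction at 0.417 d gives a rate of 1.61 /d and a half-life of 0.429 d. I carry this to the flask, whose charges of starting material and free catalyst match teal's. Because the half-life is shorter than 8.0 d, even a half-life longer by a factor of 2 reckons out at 0.156% of the starting material remaining.

**The split.** The division of the material between target and side product is the number to know well. The scatter of 0.3 percentage points sits on a side product of 91.4% but on a target of 8.1%, so the target readings count, and I average the last 4. The response to the coupling partner is uncertain, since teal shows one level. The capture ratio, target over side product at the plateau (a selectivity factor), reads 0.0864.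

**My reckoning.** If the ratio scales with the equivalents of coupling partner, the flask has a ratio of 0.173, so target is 14.7% of the charge and side product 85.3%. Teal's target reads 8.3% at 3.00 d and 8.1% at 8.00 d, so I expect no gain from waiting.

**The forecast.** It gives: all of the starting material has reacted, conversion 100%, target 13.5%, side product 86.5%, and 13.5% after the long wait. Its ground is that “Doubling the partner should raise capture by less than, or at most, twofold”. Its target is lower than mine.

**The flask.** At 8.0 d, all of the starting material has reacted: conversion >99.9%, target 12.4%, side product 87.6%, and 12.4% after the long wait.

    open intermediate → side product (k = 5.40 × 10⁻⁵ /s)
    starting material + free catalyst → free catalyst + open intermediate (k = 4.00 × 10⁻⁴ /M/s)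
    second catalyst + open intermediate ⇌ catalyst intermediate (K = 5.90 /M, k = 0.00220 /M/s)
    coupling partner + catalyst intermediate → second catalyst + target (k = 3.00 × 10⁻⁴ /M/s)
    second catalyst → spent catalyst (k = 2.40 × 10⁻⁸ /s)

**Capture again.** The forecast stands, but with the other charges and the time held, side product moves by 5 points at 0.28 mol% or 0.75 mol% of second catalyst, against the 0.5 mol% charged. The flask's capture ratio is 0.142, which is 1.64 times teal's for 2.00 times the coupling partner. For a neighbouring flask with 0.230 equiv of coupling partner, the scaled ratio gives target 4.23%, and that flask gives 4.60%.

(The earlier runs and the new flask are calculated with made-up constants, and the scatter is random.)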